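The single product at the end of a flask is a leftover, what stands between being made and being passed on, so I reckon this small fraction of the charge by itself.

| setting | larch | cedar | eta | alpha |
|---|---|---|---|---|
| starting material | 1 M | 1 M | 1.0 M | 1.0 M |
| partner | 1.2 M | 2.8 M | 2.00 M | 1.00 M |
| remark | run made earlier | run made earlier |  |  |
| time |  |  | 10 min | 10 min |

| run | time / min | single product / % | double product / % |
|---|---|---|---|
| larch | 1.33 | 16.8 | 4.7 |
| larch | 3.00 | 22.5 | 11.1 |
| larch | 4.00 | 22.5 | 15.1 |
| larch | 6.00 | 18.5 | 23.5 |
| larch | 8.00 | 15.5 | 26.3 |
| cedar | 0.500 | 16.6 | 3.9 |
| cedar | 1.00 | 24.8 | 12.2 |
| cedar | 2.00 | 23.9 | 24.8 |
| cedar | 4.00 | 14.4 | 44.2 |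
| cedar | 8.00 | 5.9 | 60.0 |

(each reading ± 1 percentage point)

- which of these holds the largest part of the starting material at the end of eta (starting material / double product / single product)
- which of these holds the largest part of the starting material at the end of alpha (starting material / double product / single product)
- how much single product is there at the end of eta, in percent of the starting material charged

- a reading or a percentage of double product counts all its forms, free or not

I measure each flask by its exposure, the equivalents of partner charged times the minutes run, which for eta is 20.0 min. With the main step alone, starting material plus partner giving single product, and partner held at its charge, the first cedar reading gives 0.164 min⁻¹, and eta would end with 96.2% single product. Next I add the step in which single product takes up partner to give double product. The last larch and cedar readings, both at 8.00 min, give 0.0755 min⁻¹ as the tail constant, the fall of the logarithm of the single-product fraction per unit of exposure, an empirical slope read off the tail with exposure counted from the partner charge. The last two readings within larch give 0.0737 min⁻¹ and those within cedar 0.0797 min⁻¹. Used in my reckoning as the constant of that second step, this slope brings eta down to 34.0%. For the rest, which I cannot name, I use the height of the tail: larch carried back to zero exposure starts at 32.0%, against 185% from the two steps. With that height I commit to 7.07% single product for eta.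

The forecast gives 8%, a little apart from my figure, with double product largest in eta and starting material largest in alpha: “Double product leads, but narrowly”.

Eta ends with 7.38% single product, and double product leads at 50.8% against 8.48% free starting material, while alpha ends with starting material largest at 29.9%.

    single product → decomposed reagent (k = 0.101 min⁻¹)
    starting material + double product ⇌ idle adduct, settled at all times (K = 6.20 M⁻¹)
    partner + single product → double product (k = 0.279 M⁻¹ min⁻¹)
    starting material + partner → single product (k = 0.199 M⁻¹ min⁻¹)

Read back through the same height, the eta result gives a tail constant of 0.0733 min⁻¹, against 0.0755 min⁻¹ from the earlier runs. The neighbour charged with 0.80 M of partner and read at the same time has an exposure of 8.00 min, so the tail reckons 17.5% single product, and that flask holds 15.5%.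

All runs come from a simulation with made-up constants.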